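The data were computed for substances that don't exist; noise was put on by code.

Early on, both earlier runs still move. Later their readings stand within the scatter, birch from about 15.0 h and ash from about 2.00 h.

| flask | substrate | partner | temperature | remark | time |
|---|---|---|---|---|---|
| birch | 0.24 M | 1.3 equiv | 0 °C | run made earlier |  |
| ash | 0.24 M | 3 equiv | 25 °C | run made earlier |  |
| theta | 0.24 M | 2.00 equiv | 45 °C |  | 3.0 h |
| delta | 0.24 M | 2.00 equiv |  | at 45 °C until 2.0 h, from then on at 5 °C | 3.0 h |
| gamma | 0.24 M | 2.00 equiv | 5 °C |  | 3.0 h |
| alpha | 0.24 M | 2.00 equiv | 25 °C |  | 3.0 h |

- birch (time / h: first product / %, double product / %): 3.00: 7.8, 1.8; 6.00: 10.7, 2.3; 10.0: 13.6, 4.7; 12.0: 14.1, 6.0; 15.0: 14.7, 6.9; 20.0: 15.7, 7.0; 25.0: 14.9, 7.1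
- ash (time / h: first product / %, double product / %): 0.833: 16.7, 18.4; 2.00: 15.5, 24.1; 2.50: 15.5, 23.3; 4.00: 16.0, 23.8; 5.00: 15.3, 23.6; 6.00: 16.2, 22.8

(standard deviation of a reading: 0.5 percentage points)



- the flask that comes out highest in share of first product in all that became first product or double product, or "all alike" when all lie within 1.5 percentage points (theta / delta / gamma / alpha / all alike)
- share of first product in all that became first product or double product, theta
- share of first product in all that became first product or double product, delta
- share of first product in all that became first product or double product, gamma
- share of first product in all that became first product or double product, alpha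

From 0 °C to 25 °C that time shrinks 7.50 times. I scale it by a constant factor per degree and set aside the different equivalents. This gives 10.0 h at 5 °C and 0.399 h at 45 °C. I call this the stop time, the hour from which first product and double product in a flask at that temperature no longer change.

So I expect theta to stand by 3.0 h. Alpha should stand too, since ash, at the same temperature, stands from 2.00 h, before 3.0 h. Delta's stop time comes before its change at 2.0 h, so I expect delta to equal theta. Gamma's stop time is later than 3.0 h, so gamma should still be moving.

A stopped flask should hold a stop share. The last readings give 67.7% for birch and 41.5% for ash, and a straight line in equivalents, with temperature set aside, gives 56.9% at 2.00 equiv. I expect theta, delta and alpha near that. Gamma should lie above that, towards the early birch share of 81.2%.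

The forecast names gamma, with theta 43.5%, delta 53%, gamma 76% and alpha 51%. Of the level stretches it says “so I read them as equilibria”. Its delta lies above its theta, whereas mine are equal.

The flasks give gamma highest: theta 59.1%, delta 59.1%, gamma 70.8%, alpha 56.0%.

    substrate + partner → other mono adduct (k = 1.85 /M/h, Ea = 78.0 kJ/mol)
    partner + other mono adduct → double product (k = 1.07 /M/h, Ea = 59.0 kJ/mol)
    partner + first product → double product (k = 4.93 /M/h, Ea = 78.0 kJ/mol)
    substrate + partner → first product (k = 1.91 /M/h, Ea = 75.0 kJ/mol)
    2 substrate → homo dimer (k = 4.21 × 10⁻⁴ /M/h, Ea = 72.0 kJ/mol)
    partner → decomposed reagent (k = 1.74 /h, Ea = 81.0 kJ/mol)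
    (constants at 25 °C)

In delta, half of the turnover up to 3.0 h of each addition to substrate is done by 1.72 min, well inside my stop time of 0.399 h, and at 0.0366 h partner decomposes 5.9 times as fast as it adds to give other mono adduct. At the change, delta holds partner, the limiting reagent, at 0% of its charge beside substrate at 51.8%. Gamma, with its stop time of 10.0 h, still holds partner at 45.9% of its charge after 3.0 h, and its share is 51.9% after 30.0 h.

Take the delta recipe with 0.41 M of substrate, equivalents held. My stop time was reckoned from temperature with the charges set aside, so this flask's first temperature gives the same 0.399 h, before the change at 2.0 h, and I expect it to stand by then. This neighbour flask ends with partner at 0% of its charge and substrate at 38%, and its share is 46.0%.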